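**Conventions.** Guaiane numbering is used throughout: five-membered ring C1–C5; seven-membered ring C1, C5, C6, C7, C8, C9, C10; C14 is the methyl on C10, C15 the methyl on C4, C11–C13 the isopropyl group on C7. Intermediates that lack C15 are named as 15-norguaianes. Compound numbers 1–25 are those of the steps below.

## Analysis of the target

Target 25 is the vanillate (4-hydroxy-3-methoxybenzoate) of a guaiane dienol. A cyclopentene (C1–C5, C3=C4, methyl on C4) is fused through C1–C5 to a cycloheptene (C1, C5–C10) that carries the tetrasubstituted ring-fusion alkene C1=C10, a methyl on C10, an isopropyl on C7 and the ester oxygen on C8. The three stereocentres are 5R, 7R and 8S: the C8 oxygen and the C7 isopropyl group are trans, and H5 lies on the face of the isopropyl group, opposite to the oxygen. C7 and C8 are neighbours, but C5 is separated from them by the C6 methylene and the flat C1=C10 unit, so configuration cannot simply be relayed from one half to the other. C5–H is doubly allylic (between C1=C10 and C3=C4), and any carbonyl placed at C4 or C8 on the way sits β,γ to C1=C10 and can pull it into conjugation. The aryl ester and the free phenol limit the use of base at the end. The difficulty is therefore a seven-membered ring with a tetrasubstituted alkene in a defined position, a remote stereochemical relation, and two non-conjugated alkenes that must not move. The strategy rests on reading the seven-membered ring as a cis,cis-cyclohepta-1,4-diene: C1=C10 is one alkene, a temporary second one is placed at C7=C8, and the ring is fused at C1–C5. That is the product pattern of a divinylcyclopropane rearrangement that joins a three-carbon unit C6–C7–C8 (carrying the isopropyl group) to the four-carbon diene C9=C10–C1=C5, which is an isopropenyl group on a cyclopentene.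

## Retrosynthetic reasoning

**Phenol.** Target 25 is taken back to its aryl silyl ether 24. The free phenol would be acylated or sulfonylated in the steps that precede, and fluoride removal at the end asks nothing of the skipped diene or the ester.

**C4–C15 and the C3=C4 alkene.** The C4 methyl is cut from 24 to give alkenyl triflate 23, which comes from ketone 21 and that from dioxolane 20. The alkene is placed by enolisation toward the C3 methylene and not by dehydration of a tertiary carbinol, because an elimination would be free to run toward C5 and give the conjugated C4=C5/C1=C10 diene. C3=C4 is introduced this late because a trisubstituted alkene there would compete in the hydrogenation that sets C7. The dioxolane carries C4 through everything before.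

**C8–O acyl bond.** Ester 20 is cut into alcohol 16 and the protected acid 19, made in one operation from vanillic acid 17. Acylation with retention keeps the C8 configuration, and the benzoate, having no α-hydrogen, then serves as the protecting group of C8 during the C4 chemistry.

**C7–H and C8–H.** Alcohol 16 is traced to allylic alcohol 15 by removing the two hydrogens across C6=C7, and 15 to enone 14. C8 is set by a catalyst-controlled carbonyl reduction, which makes it independent of the distant C5. C7 is then set by the C8 hydroxyl itself, which delivers hydrogen to its own face, so H7 becomes cis to oxygen and the isopropyl group trans. A hydrogenation across C7=C8 could not do this, since syn addition there would make H7 and H8 cis.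

**Carbon for oxygen at C8.** Enone 14 is traced through diol 13 and hydroxy ester 12 to the conjugated ester 10. The ester carbon is used before it is removed: as the acceptor of an extended enolate it allows the alkene to be moved from C7=C8 to C6=C7 while oxygen is put on C8, and glycol cleavage then leaves the enone directly. Degrading the ester carbon while C7=C8 is still in place was set aside. It would leave a C8 carbonyl whose readily enolisable neighbour is C9 (doubly activated by C1=C10), so the unsaturation could not be brought back regioselectively to C6=C7.

**Key disconnection, C8–C9 and C5–C6.** Ester 10 is a cyclohepta-1,4-diene and is opened to diene 4 and vinyldiazoacetate 8 through the cis-divinylcyclopropane 9. Cutting here removes the whole seven-membered ring in one step, gives two small achiral fragments, and explains the position of C1=C10, which the rearrangement can place nowhere else. The forward reaction must cyclopropanate the isopropenyl group only, put the two alkenyl groups cis on the cyclopropane, and do so enantioselectively, because the cyclopropane configuration becomes that of C5.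

**Fragments.** Diene 4 comes from dienone 3 by ketalisation without alkene migration, and 3 from vinylogous ester 1 by carbonyl addition and transposition. Diazo ester 8 comes from β,γ-unsaturated ester 7 by diazo transfer, and 7 from allenoate 5 by conjugate addition of an isopropyl group.

## Alternatives that were turned down

**Alternative 1:** Wagner–Meerwein ring reorganisation. The C1–C5 bond is traced back to a C5–C10 bond of a cis-fused octalin, the eudesmane-type mesylate A1. In the forward step, buffered solvolysis of A1 in a carboxylic acid ionises C1, C5 shifts from C10 to C1, and the C10 cation loses a proton toward C1 to give the silyl ether A2 of the target dienol. In its favour: the stereocentres are set on six-membered rings, where conformational control is well understood. C3=C4, the C4 methyl and the C8 oxygen are in place before the skeleton changes. A2 is only a desilylation and an acylation away from the target. On the endgame this alternative is clearly stronger than the chosen route, which needs ten steps after its key step. Against it: A1 has five stereocentres, of which C1 and C10 exist only to be destroyed. The leaving group must be anti-periplanar to C5–C10 in a mobile cis-decalin, and the unusual trans relation of H5 and H7 has to be built into the decalin by a long linear sequence. The cationic step has several exits: proton loss toward C9 or C14, participation of the homoallylic C3=C4 alkene, and plain elimination toward C2. The product, with its doubly allylic C5–H, must survive warm acid. In exchange for its longer endgame, the chosen strategy offers a ring-forming step whose alkene position is dictated by a pericyclic mechanism and whose absolute configuration comes from a catalyst and two achiral fragments.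

**Alternative 2:** Buchner ring expansion. C1–C5 and C5–C6 are cut, so that the seven-membered ring becomes the benzene ring of thymol A3, carried as the achiral diazoketone A4. In the forward step a monovalent copper carbene with a chiral bis(oxazoline) adds across the arene C1–C6 bond and the norcaradiene opens to azulenone A5. In its favour: thymol already holds the isopropyl group, the methyl group and the oxygen at what become C7, C10 and C8, and the bicyclic skeleton is reached in very few steps with one asymmetric catalytic event. In step count to the ring system this is the strongest of all the routes considered, and stronger than the chosen one. Against it: A5 is a cycloheptatriene with alkenes at C1=C10, C6=C7 and C8=C9, of which only the first is wanted. Its C5–H is α to the C4 ketone and part of a triene that equilibrates with the norcaradiene, so the only stereocentre is configurationally fragile and acid-sensitive. Turning A5 into the target requires hydrolysing the enol ether to a C8 ketone, reducing C6=C7 with control at C7, reducing C8 with control, and keeping C1=C10 fixed, all on a cross-conjugated system where alkenes migrate easily. Carbene addition to the methyl-bearing ortho bond and aromatic substitution on the electron-rich ring are further leaks. The chosen strategy gives instead a ring with exactly two isolated alkenes and a C5 centre that is not next to a carbonyl until the last steps.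

**Alternative 3:** Cope rearrangement of a bicyclo[3.1.0]hexene. C8–C9 is cut and C1–C6 re-formed, giving the bicyclic divinylcyclopropane A6 with a bridgehead isopropenyl group and an exo (E)-enol ether on C6. Heating A6 forms C8–C9 and opens the cyclopropane to triene A7, the methoxymethyl ether of the 6,7-dehydro dienol. In its favour: it uses the same stereospecific boat rearrangement. The five-membered ring arrives finished, and the C8 oxygen arrives with its configuration transmitted from the enol ether geometry, so no carbon-for-oxygen exchange and no late C4 ketone are needed. After the key step this alternative is shorter than the chosen route. Against it: the difficulty is moved into A6, which needs three defined cyclopropane stereocentres including a quaternary bridgehead, and a trisubstituted enol ether of one geometry, the wrong isomer giving the C8 epimer. Preparing it would cost more steps than are saved. A7 has a C5–H flanked by three alkenes. Its acetal must be removed with acid, and its C6=C7 alkene must be hydrogenated under hydroxyl direction in the presence of the equally trisubstituted C3=C4. The chosen strategy keeps C3=C4 masked as a dioxolane during that hydrogenation and draws its cyclopropane from an intermolecular, catalyst-controlled step on simple fragments.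

Key step: step 5

**Assumptions.**
- Methyl buta-2,3-dienoate 5 is taken as a purchased material.
- The sense of induction of Rh2(R-DOSP)4 is assumed to follow the usual pattern of its cyclopropanations with donor–acceptor carbenoids, which gives 9 as drawn and, through the boat rearrangement, 5S in 10; if the substrate responds in the opposite sense, Rh2(S-DOSP)4 is used and nothing else changes.
- The C5 descriptor changes from S to R in step 15 only because the priorities at C4 change; no bond at C5 is touched.

## Route

Step 1
Reactants: 1 3-ethoxycyclopent-2-en-1-one
Product: 3 3-(prop-1-en-2-yl)cyclopent-2-en-1-one, via tertiary allylic carbinol 2 (not isolated)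
Conditions: CH2=C(CH3)MgBr (1.3 equiv), THF, 0 °C; then 1 M HCl, 0 °C to rt
Reagents that add atoms: isopropenylmagnesium bromide, CC(=C)[Mg]Br; water, O
Why: 1,2-Addition of the Grignard reagent to the vinylogous ester gives carbinol 2, which ionises on acidification and is hydrolysed with allylic transposition to the 3-substituted enone (Stork–Danheiser sequence); no stereocentre is formed.

Step 2
Reactants: 3 3-(prop-1-en-2-yl)cyclopent-2-en-1-one
Product: 4 7-(prop-1-en-2-yl)-1,4-dioxaspiro[4.4]non-6-ene
Conditions: Me3SiOCH2CH2OSiMe3 (1.5 equiv), Me3SiOTf (5 mol%), CH2Cl2, −78 °C; pyridine quench; chromatography on Et3N-deactivated silica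
Reagents that add atoms: 1,2-bis(trimethylsilyloxy)ethane, C[Si](C)(C)OCCO[Si](C)(C)C
Why: Aprotic silyl-triflate-catalysed ketalisation at low temperature converts enones into dioxolanes without moving the double bond, which protic glycol conditions would not guarantee for a cross-conjugated dienone; the ketal makes the diene electron-rich and masks C4 until after the hydrogenation.

Step 3
Reactants: 5 methyl buta-2,3-dienoate
Product: 7 methyl 4-methyl-3-methylidenepentanoate, via chloromagnesium dienolate 6 (not isolated)
Conditions: iPrMgCl (1.2 equiv), CuI (10 mol%, monovalent copper), THF, −78 °C; then cold 1 M HCl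
Reagents that add atoms: isopropylmagnesium chloride, CC(C)[Mg]Cl
Why: Copper-catalysed conjugate addition of the Grignard reagent to the central allene carbon gives dienolate 6, and kinetic protonation at the α-carbon leaves the new 1,1-disubstituted alkene out of conjugation; this entry is chosen because a phosphorus ylide would only deprotonate a β-keto ester precursor instead of methylenating it.

Step 4
Reactants: 7 methyl 4-methyl-3-methylidenepentanoate
Product: 8 methyl 2-diazo-4-methyl-3-methylidenepentanoate
Conditions: 4-acetamidobenzenesulfonyl azide (1.3 equiv), DBU (1.5 equiv), MeCN, 0 °C; cold pentane extraction; used at once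
Reagents that add atoms: 4-acetamidobenzenesulfonyl azide, CC(=O)Nc1ccc(cc1)S(=O)(=O)N=[N+]=[N-]
Why: Regitz diazo transfer to the methylene that is both allylic and α to the ester is the standard entry to vinyldiazoacetates from β,γ-unsaturated esters; 8 is kept cold and dilute because vinyldiazo compounds with an unsubstituted terminus cyclise slowly to pyrazoles.

Step 5
Reactants: 4 7-(prop-1-en-2-yl)-1,4-dioxaspiro[4.4]non-6-ene; 8 methyl 2-diazo-4-methyl-3-methylidenepentanoate
Product: 10 methyl (5S)-4,4-ethylenedioxy-15-norguaia-1(10),7-diene-8-carboxylate, via cis-divinylcyclopropane 9 (not isolated)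
Conditions: Rh2(R-DOSP)4 (1 mol%, divalent rhodium), 4 (1.0 equiv), 8 (1.5 equiv, added over 2 h), hexanes, −40 °C to rt; then 50 °C, 1 h
Reagents that add atoms: none
Why: Loss of dinitrogen from 8 at the dirhodium catalyst gives a donor–acceptor vinylcarbenoid, which cyclopropanates the terminal CH2 of the isopropenyl group of 4 in a concerted asynchronous addition (C8–C9 leading, then C8–C10), the trisubstituted ring alkene being too hindered to compete. The cyclopentenyl group, which stabilises the developing positive charge at C10, takes the position syn to the vinyl group of the carbenoid as is usual for these carbenoids, so 9 is a cis-divinylcyclopropane and rearranges at or near room temperature through the boat [3,3] transition state, breaking C8–C10 and forming C5–C6. This is the known tandem cyclopropanation–Cope rearrangement (formal [4+3] cycloaddition) of vinyldiazoacetates with dienes, applied to a 1-alkenylcycloalkene. The seven-membered ring is closed in the sigmatropic step as a ring expansion of the three-membered ring, not as a cyclisation of a chain, which is why the cis,cis-cyclohepta-1,4-diene with C1=C10 at the ring fusion and C7=C8 next to the ester is the only constitution available. C5 is the one new stereocentre that survives: the chiral catalyst fixes the cyclopropane centres C8 and C10, and the boat geometry, with H5 turned inward as the cis substituent of the ring alkene terminus, relays that configuration to C5 while C8 and C10 become trigonal. The step needs site selectivity (secured by the substitution pattern of the two alkenes), cis selectivity in the cyclopropanation (secured by the conjugating cyclopentenyl group) and face selectivity at the carbenoid (secured by the catalyst, helped by the methyl ester and the hydrocarbon solvent in which this catalyst family performs best). The allylic dioxolane is tolerated as long as the mixture stays cold and acid-free, since cyclopropanation of an electron-rich diene outruns ylide formation or C–H insertion at the acetal.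

Step 6
Reactants: 10 methyl (5S)-4,4-ethylenedioxy-15-norguaia-1(10),7-diene-8-carboxylate
Product: 12 methyl (5S)-4,4-ethylenedioxy-8-hydroxy-15-norguaia-1(10),6-diene-8-carboxylate (both C8 epimers), via lithium dienolate 11 (not isolated)
Conditions: LiN(iPr)2 (1.3 equiv), THF/DMPU, −78 °C; then 2-(phenylsulfonyl)-3-phenyloxaziridine (1.5 equiv), −78 °C; AcOH quench
Reagents that add atoms: 2-(phenylsulfonyl)-3-phenyloxaziridine, O=S(=O)(c1ccccc1)N1OC1c1ccccc1
Why: γ-Deprotonation at the ring methylene C6, whose axial C–H overlaps with the enoate π system while the isopropyl C–H lies in the alkene plane to avoid allylic strain, gives the extended dienolate 11, which takes up electrophilic oxygen at the α-carbon C8 as ester dienolates do (deconjugative α-hydroxylation); the alkene is thereby moved to C6=C7 and oxygen placed on C8 in one operation, and the C8 configuration is irrelevant because it is erased in step 8.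

Step 7
Reactants: 12 methyl (5S)-4,4-ethylenedioxy-8-hydroxy-15-norguaia-1(10),6-diene-8-carboxylate
Product: 13 (5S)-4,4-ethylenedioxy-8-(hydroxymethyl)-15-norguaia-1(10),6-dien-8-ol (both C8 epimers)
Conditions: LiAlH4 (2 equiv), THF, 0 °C; aqueous potassium sodium tartrate work-up
Reagents that add atoms: none
Why: Hydride reduction of the α-hydroxy ester gives the 1,2-diol; the dioxolane and both unactivated alkenes are inert to LiAlH4.

Step 8
Reactants: 13 (5S)-4,4-ethylenedioxy-8-(hydroxymethyl)-15-norguaia-1(10),6-dien-8-ol
Product: 14 (5S)-4,4-ethylenedioxy-15-norguaia-1(10),6-dien-8-one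
Conditions: NaIO4 (1.5 equiv), THF/pH 7 phosphate buffer, 0 °C
Reagents that add atoms: none
Why: Periodate glycol cleavage removes the former ester carbon as formaldehyde and leaves the C8 ketone already conjugated with C6=C7, so the enone is reached without ever enolising a C8 ketone (which would go toward C9); the neutral buffer protects the dioxolane and keeps C1=C10 from moving through the acidic C9 position.

Step 9
Reactants: 14 (5S)-4,4-ethylenedioxy-15-norguaia-1(10),6-dien-8-one
Product: 15 (5S,8S)-4,4-ethylenedioxy-15-norguaia-1(10),6-dien-8-ol
Conditions: (R)-2-methyl-CBS-oxazaborolidine (0.3 equiv), catecholborane (1.8 equiv), toluene, −78 °C; MeOH, then aqueous NaOH work-up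
Reagents that add atoms: none
Why: Corey–Bakshi–Shibata reduction in the 1,2-sense: the α-branched alkenyl carbon C7 acts as the large and the C9 methylene as the small carbonyl substituent, so the (R)-catalyst should deliver hydride to the face that gives 8S, and the remote C5 centre should not override catalyst control.

Step 10
Reactants: 15 (5S,8S)-4,4-ethylenedioxy-15-norguaia-1(10),6-dien-8-ol
Product: 16 (5S,7R,8S)-4,4-ethylenedioxy-15-norguai-1(10)-en-8-ol
Conditions: [Rh(nbd)(dppb)]BF4 (5 mol%, monovalent rhodium), H2 (55 bar), CH2Cl2, rt
Reagents that add atoms: none
Why: Hydroxyl-directed homogeneous hydrogenation: the cationic rhodium centre binds the C8 hydroxyl and adds hydrogen to C6=C7 from the hydroxyl face, so H7 becomes cis to oxygen and the isopropyl group trans (7R); this catalyst class does not reduce the unfunctionalised tetrasubstituted C1=C10 alkene, and high pressure suppresses isomerisation of the allylic alcohol.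

Step 11
Reactants: 17 vanillic acid (4-hydroxy-3-methoxybenzoic acid)
Product: 19 4-(tert-butyldimethylsilyloxy)-3-methoxybenzoic acid, via bis-silylated vanillate 18 (not isolated)
Conditions: tBuMe2SiCl (2.3 equiv), imidazole (5 equiv), DMF, rt; then AcOH/THF/H2O (3:1:1), rt
Reagents that add atoms: tert-butyldimethylsilyl chloride, CC(C)(C)[Si](C)(C)Cl
Why: Exhaustive silylation followed by selective hydrolysis of the labile silyl ester leaves the aryl silyl ether; the phenol has to be blocked so that the acid does not acylate itself in step 12 and is not sulfonylated in step 14.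

Step 12
Reactants: 16 (5S,7R,8S)-4,4-ethylenedioxy-15-norguai-1(10)-en-8-ol; 19 4-(tert-butyldimethylsilyloxy)-3-methoxybenzoic acid
Product: 20 (5S,7R,8S)-4,4-ethylenedioxy-15-norguai-1(10)-en-8-yl 4-(tert-butyldimethylsilyloxy)-3-methoxybenzoate
Conditions: EDC·HCl (1.5 equiv), DMAP (1.0 equiv), CH2Cl2, 0 °C to rt
Reagents that add atoms: none
Why: Carbodiimide/DMAP (Steglich) acylation of the secondary alcohol proceeds with retention at C8; the final ester is installed now because a benzoate has no α-hydrogen and can protect C8 through the remaining base and palladium steps.

Step 13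
Reactants: 20 (5S,7R,8S)-4,4-ethylenedioxy-15-norguai-1(10)-en-8-yl 4-(tert-butyldimethylsilyloxy)-3-methoxybenzoate
Product: 21 (5S,7R,8S)-4-oxo-15-norguai-1(10)-en-8-yl 4-(tert-butyldimethylsilyloxy)-3-methoxybenzoate
Conditions: PPTS (0.2 equiv), acetone/H2O (10:1), 40 °C, stopped at full conversion; the product is used without storage
Reagents that add atoms: water, O
Why: Mild acid hydrolysis of the dioxolane; a weak acid is chosen because the β,γ-unsaturated ketone 21 can move C1=C10 into conjugation through its C4 enol, as with other β,γ-unsaturated ketones that are released from ketals under weak acid, while the aryl silyl ether and the benzoate are stable to these conditions.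

Step 14
Reactants: 21 (5S,7R,8S)-4-oxo-15-norguai-1(10)-en-8-yl 4-(tert-butyldimethylsilyloxy)-3-methoxybenzoate
Product: 23 (5S,7R,8S)-4-(trifluoromethanesulfonyloxy)-15-norguaia-1(10),3-dien-8-yl 4-(tert-butyldimethylsilyloxy)-3-methoxybenzoate, via potassium enolate 22 (not isolated)
Conditions: KN(SiMe3)2 (1.15 equiv), THF, −78 °C (ketone added to the base); then N-(5-chloropyridin-2-yl)bis(trifluoromethanesulfonyl)imide (1.3 equiv), −78 °C; aqueous NH4Cl
Reagents that add atoms: N-(5-chloropyridin-2-yl)bis(trifluoromethanesulfonyl)imide, O=S(=O)(N(c1ccc(Cl)cn1)S(=O)(=O)C(F)(F)F)C(F)(F)F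
Why: Kinetic deprotonation by the hindered amide base should take the accessible C3 methylene and not the ring-fusion methine C5, and O-sulfonylation of enolate 22 fixes the alkene at C3=C4; the alkene position is thus set by enolisation and not by an elimination that would favour the conjugated C4=C5 isomer.

Step 15
Reactants: 23 (5S,7R,8S)-4-(trifluoromethanesulfonyloxy)-15-norguaia-1(10),3-dien-8-yl 4-(tert-butyldimethylsilyloxy)-3-methoxybenzoate
Product: 24 (5R,7R,8S)-guaia-1(10),3-dien-8-yl 4-(tert-butyldimethylsilyloxy)-3-methoxybenzoate
Conditions: MeZnCl (2.5 equiv), Pd(PPh3)4 (5 mol%, zerovalent palladium), THF, 0 °C to rt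
Reagents that add atoms: methylzinc chloride, C[Zn]Cl
Why: Negishi cross-coupling of the alkenyl triflate (oxidative addition, transmetalation, reductive elimination) installs the C4 methyl group without moving the alkene; the organozinc reagent leaves the aryl ester and the silyl ether untouched.

Step 16
Reactants: 24 (5R,7R,8S)-guaia-1(10),3-dien-8-yl 4-(tert-butyldimethylsilyloxy)-3-methoxybenzoate
Product: 25 (5R,7R,8S)-guaia-1(10),3-dien-8-yl 4-hydroxy-3-methoxybenzoate
Conditions: Bu4NF (1.1 equiv), AcOH (1.2 equiv), THF, 0 °C
Reagents that add atoms: none
Why: Fluoride cleaves the aryl silyl ether quickly; buffering with acetic acid keeps the medium from becoming basic enough to transesterify the vanillate or isomerise the skipped diene.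

## Compound list

1 | 3-ethoxycyclopent-2-en-1-one | CCOC1=CC(=O)CC1 | starting material
2 | 3-ethoxy-1-(prop-1-en-2-yl)cyclopent-2-en-1-ol (formed as its bromomagnesium alkoxide) | CCOC1=CC(O)(C(C)=C)CC1 | intermediate (not isolated)
3 | 3-(prop-1-en-2-yl)cyclopent-2-en-1-one | CC(=C)C1=CC(=O)CC1 | intermediate
4 | 7-(prop-1-en-2-yl)-1,4-dioxaspiro[4.4]non-6-ene | C=C(C)C1=CC2(OCCO2)CC1 | intermediate
5 | methyl buta-2,3-dienoate | COC(=O)C=C=C | starting material
6 | chloromagnesium 1-methoxy-4-methyl-3-methylidenepent-1-en-1-olate (dienolate of 7) | COC(O[Mg]Cl)=CC(=C)C(C)C | intermediate (not isolated)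
7 | methyl 4-methyl-3-methylidenepentanoate | COC(=O)CC(=C)C(C)C | intermediate
8 | methyl 2-diazo-4-methyl-3-methylidenepentanoate | COC(=O)C(=[N+]=[N-])C(=C)C(C)C | intermediate
9 | methyl (1R,2R)-2-(1,4-dioxaspiro[4.4]non-6-en-7-yl)-2-methyl-1-(3-methylbut-1-en-2-yl)cyclopropane-1-carboxylate | COC(=O)[C@@]1(C(=C)C(C)C)C[C@]1(C)C1=CC2(OCCO2)CC1 | intermediate (not isolated)
10 | methyl (5S)-4,4-ethylenedioxy-15-norguaia-1(10),7-diene-8-carboxylate | COC(=O)C1=C(C(C)C)C[C@H]2C(CCC23OCCO3)=C(C)C1 | intermediate
11 | lithium dienolate of 10 (C6=C7, C8=C(OLi)OMe) | COC(O[Li])=C1C(C(C)C)=C[C@H]2C(CCC23OCCO3)=C(C)C1 | intermediate (not isolated)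
12 | methyl (5S)-4,4-ethylenedioxy-8-hydroxy-15-norguaia-1(10),6-diene-8-carboxylate (C8 epimers) | COC(=O)C1(O)C(C(C)C)=C[C@H]2C(CCC23OCCO3)=C(C)C1 | intermediate
13 | (5S)-4,4-ethylenedioxy-8-(hydroxymethyl)-15-norguaia-1(10),6-dien-8-ol (C8 epimers) | OCC1(O)C(C(C)C)=C[C@H]2C(CCC23OCCO3)=C(C)C1 | intermediate
14 | (5S)-4,4-ethylenedioxy-15-norguaia-1(10),6-dien-8-one | O=C1C(C(C)C)=C[C@H]2C(CCC23OCCO3)=C(C)C1 | intermediate
15 | (5S,8S)-4,4-ethylenedioxy-15-norguaia-1(10),6-dien-8-ol | O[C@H]1CC(C)=C2CCC3(OCCO3)[C@H]2C=C1C(C)C | intermediate
16 | (5S,7R,8S)-4,4-ethylenedioxy-15-norguai-1(10)-en-8-ol | O[C@H]1CC(C)=C2CCC3(OCCO3)[C@H]2C[C@@H]1C(C)C | intermediate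
17 | vanillic acid (4-hydroxy-3-methoxybenzoic acid) | COc1cc(C(=O)O)ccc1O | starting material
18 | tert-butyldimethylsilyl 4-(tert-butyldimethylsilyloxy)-3-methoxybenzoate | COc1cc(C(=O)O[Si](C)(C)C(C)(C)C)ccc1O[Si](C)(C)C(C)(C)C | intermediate (not isolated)
19 | 4-(tert-butyldimethylsilyloxy)-3-methoxybenzoic acid | COc1cc(C(=O)O)ccc1O[Si](C)(C)C(C)(C)C | intermediate
20 | (5S,7R,8S)-4,4-ethylenedioxy-15-norguai-1(10)-en-8-yl 4-(tert-butyldimethylsilyloxy)-3-methoxybenzoate | COc1cc(C(=O)O[C@H]2CC(C)=C3CCC4(OCCO4)[C@H]3C[C@@H]2C(C)C)ccc1O[Si](C)(C)C(C)(C)C | intermediate
21 | (5S,7R,8S)-4-oxo-15-norguai-1(10)-en-8-yl 4-(tert-butyldimethylsilyloxy)-3-methoxybenzoate | COc1cc(C(=O)O[C@H]2CC(C)=C3CCC(=O)[C@H]3C[C@@H]2C(C)C)ccc1O[Si](C)(C)C(C)(C)C | intermediate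
22 | potassium enolate of 21 (C3=C4–OK) | COc1cc(C(=O)O[C@H]2CC(C)=C3CC=C(O[K])[C@H]3C[C@@H]2C(C)C)ccc1O[Si](C)(C)C(C)(C)C | intermediate (not isolated)
23 | (5S,7R,8S)-4-(trifluoromethanesulfonyloxy)-15-norguaia-1(10),3-dien-8-yl 4-(tert-butyldimethylsilyloxy)-3-methoxybenzoate | COc1cc(C(=O)O[C@H]2CC(C)=C3CC=C(OS(=O)(=O)C(F)(F)F)[C@H]3C[C@@H]2C(C)C)ccc1O[Si](C)(C)C(C)(C)C | intermediate
24 | (5R,7R,8S)-guaia-1(10),3-dien-8-yl 4-(tert-butyldimethylsilyloxy)-3-methoxybenzoate | COc1cc(C(=O)O[C@H]2CC(C)=C3CC=C(C)[C@H]3C[C@@H]2C(C)C)ccc1O[Si](C)(C)C(C)(C)C | intermediate
25 | (5R,7R,8S)-guaia-1(10),3-dien-8-yl 4-hydroxy-3-methoxybenzoate, i.e. (6S,7R,8aR)-1,4-dimethyl-7-(propan-2-yl)-3,5,6,7,8,8a-hexahydroazulen-6-yl 4-hydroxy-3-methoxybenzoate | COc1cc(C(=O)O[C@H]2CC(C)=C3CC=C(C)[C@H]3C[C@@H]2C(C)C)ccc1O | target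

## Step count and least certain steps

Total: 16 steps. Longest linear sequence: 13 steps from 1 (steps 1, 2, 5–10, 12–16). Steps 3 and 4 (diazo ester) and step 11 (protected acid) are side branches.

**Step 5 (key step).** The most likely failure is erosion of enantiocontrol. The isopropyl group on the carbon next to the carbenoid centre crowds the catalyst pocket, and internally substituted vinylcarbenoids are the less well-behaved members of this class with prolinate catalysts. Two further leaks are slow cyclisation of 8 to a pyrazole before it reaches the catalyst, and formation of some trans-divinylcyclopropane, which rearranges only on heating and then through a diradical that erodes the stereochemistry. Fallback: move the origin of absolute configuration from the carbenoid step to the ketone reduction. Setting out from 4 and 8, the cycloaddition is run with achiral Rh2(O2CC7H15)4 (divalent rhodium) and gives 10 together with its enantiomer, methyl (5R)-4,4-ethylenedioxy-15-norguaia-1(10),7-diene-8-carboxylate F1. Steps 6 to 8 carry the racemate on through the enantiomeric hydroxy ester F2, the enantiomeric diol F3 and the enantiomeric enone F4. The reduction of step 9 then acts on both enantiomers of the enone with the same catalyst-controlled facial preference. It should give 15 and its C5 epimer, (5R,8S)-4,4-ethylenedioxy-15-norguaia-1(10),6-dien-8-ol F5, as diastereomers that are separated by chromatography. The route is rejoined at 15, at the price of half the material.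

**Step 6.** The most likely failure is proton removal at the wrong γ-position: the isopropyl methine lies syn to the ester carbonyl and can be reached by a carbonyl-bound amide base. Oxygen transfer to C6 instead of the crowded C8 is the second possibility. The first is partly self-correcting: an isopropylidene isomer would also give, after steps 7–9, an allylic alcohol whose directed hydrogenation sets the same C7 configuration. Fallback: use the existing C7=C8 alkene as an enamide instead of relying on dienolate regiochemistry. Setting out from 10, saponification (KOSiMe3, THF, 50 °C) gives the enoic acid F6. Diphenylphosphoryl azide and Et3N in toluene convert it into the acyl azide F7, which undergoes Curtius rearrangement at 80 °C to the vinyl isocyanate F8, and methanol traps this as the methyl enecarbamate F9. PhSeCl at −78 °C attacks the enecarbamate at C7, and hydrolysis with aqueous NaHCO3 gives the 7-phenylselanyl ketone F10. Oxidation with NaIO4 and syn elimination of the selenoxide toward C6 returns to the route at 14.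

**Step 10.** The most likely failure is incomplete facial direction, or isomerisation of the allylic alcohol to a ketone, because the seven-membered ring is flexible and the isopropyl group crowds the carbinol to which the metal must bind. Over-reduction of C1=C10 is the lesser worry with cationic rhodium. Fallback: set C7 by steric control and correct C8 afterwards by inversion. Setting out from 14, reduction with the (S)-oxazaborolidine and catecholborane gives the 8R allylic alcohol F11, and tBuPh2SiCl/imidazole gives its silyl ether F12. Heterogeneous hydrogenation (Rh/Al2O3, H2, EtOAc) from the face away from the silyloxy group gives the saturated silyl ether F13, in which H7 has the required orientation. Bu4NF then gives the (5S,7R,8R) alcohol F14. Mitsunobu esterification of this alcohol with 19 (PPh3, diisopropyl azodicarboxylate) inverts C8 and delivers 20, where the route is rejoined.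

**Step 14.** The most likely failure is enolisation toward C5, which is α to the carbonyl and allylic to C1=C10. It would epimerise C5 or lead to a dienyl triflate, and the same feature makes 21 prone to alkene migration already during step 13. Fallback: place the alkene by a syn elimination instead of by enolate regiochemistry. Setting out from 21, MeMgBr/CeCl3 (THF, −78 °C) adds to the ketone from the face of H5 and gives the tertiary alcohol F15, whose hydroxyl is trans to H5. Dehydration with methyl N-(triethylammoniosulfonyl)carbamate (Burgess reagent), a syn elimination for which H5 is not available, should give the C3=C4 alkene and so returns to the route at 24.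

## Further compounds

F1 | step 5 | methyl (5R)-4,4-ethylenedioxy-15-norguaia-1(10),7-diene-8-carboxylate (enantiomer of 10) | COC(=O)C1=C(C(C)C)C[C@@H]2C(CCC23OCCO3)=C(C)C1
F2 | step 5 | methyl (5R)-4,4-ethylenedioxy-8-hydroxy-15-norguaia-1(10),6-diene-8-carboxylate (enantiomeric series of 12) | COC(=O)C1(O)C(C(C)C)=C[C@@H]2C(CCC23OCCO3)=C(C)C1
F3 | step 5 | (5R)-4,4-ethylenedioxy-8-(hydroxymethyl)-15-norguaia-1(10),6-dien-8-ol (enantiomeric series of 13) | OCC1(O)C(C(C)C)=C[C@@H]2C(CCC23OCCO3)=C(C)C1
F4 | step 5 | (5R)-4,4-ethylenedioxy-15-norguaia-1(10),6-dien-8-one (enantiomer of 14) | O=C1C(C(C)C)=C[C@@H]2C(CCC23OCCO3)=C(C)C1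
F5 | step 5 | (5R,8S)-4,4-ethylenedioxy-15-norguaia-1(10),6-dien-8-ol (C5 epimer of 15) | O[C@H]1CC(C)=C2CCC3(OCCO3)[C@@H]2C=C1C(C)C
F6 | step 6 | (5S)-4,4-ethylenedioxy-15-norguaia-1(10),7-diene-8-carboxylic acid | OC(=O)C1=C(C(C)C)C[C@H]2C(CCC23OCCO3)=C(C)C1
F7 | step 6 | (5S)-4,4-ethylenedioxy-15-norguaia-1(10),7-diene-8-carbonyl azide | [N-]=[N+]=NC(=O)C1=C(C(C)C)C[C@H]2C(CCC23OCCO3)=C(C)C1
F8 | step 6 | (5S)-4,4-ethylenedioxy-8-isocyanato-15-norguaia-1(10),7-diene | O=C=NC1=C(C(C)C)C[C@H]2C(CCC23OCCO3)=C(C)C1
F9 | step 6 | methyl N-[(5S)-4,4-ethylenedioxy-15-norguaia-1(10),7-dien-8-yl]carbamate | COC(=O)NC1=C(C(C)C)C[C@H]2C(CCC23OCCO3)=C(C)C1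
F10 | step 6 | (5S)-4,4-ethylenedioxy-7-(phenylselanyl)-15-norguai-1(10)-en-8-one (C7 epimers) | O=C1C([Se]c3ccccc3)(C(C)C)C[C@H]2C(CCC24OCCO4)=C(C)C1
F11 | step 10 | (5S,8R)-4,4-ethylenedioxy-15-norguaia-1(10),6-dien-8-ol | O[C@@H]1CC(C)=C2CCC3(OCCO3)[C@H]2C=C1C(C)C
F12 | step 10 | tert-butyldiphenylsilyl ether of F11 | CC(C)(C)[Si](c1ccccc1)(c1ccccc1)O[C@@H]1CC(C)=C2CCC3(OCCO3)[C@H]2C=C1C(C)C
F13 | step 10 | tert-butyldiphenylsilyl ether of (5S,7R,8R)-4,4-ethylenedioxy-15-norguai-1(10)-en-8-ol | CC(C)(C)[Si](c1ccccc1)(c1ccccc1)O[C@@H]1CC(C)=C2CCC3(OCCO3)[C@H]2C[C@@H]1C(C)C
F14 | step 10 | (5S,7R,8R)-4,4-ethylenedioxy-15-norguai-1(10)-en-8-ol | O[C@@H]1CC(C)=C2CCC3(OCCO3)[C@H]2C[C@@H]1C(C)C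
F15 | step 14 | (4R,5S,7R,8S)-4-hydroxyguai-1(10)-en-8-yl 4-(tert-butyldimethylsilyloxy)-3-methoxybenzoate (hydroxyl trans to H5) | COc1cc(C(=O)O[C@H]2CC(C)=C3CC[C@@](C)(O)[C@H]3C[C@@H]2C(C)C)ccc1O[Si](C)(C)C(C)(C)C
A1 | alternative 1 | cis-fused 8-(tert-butyldimethylsilyloxy)eudesm-3-en-1-yl methanesulfonate (sulfonate trans to the angular methyl) | CS(=O)(=O)O[C@H]1CC=C(C)[C@H]2C[C@H](C(C)C)[C@@H](O[Si](C)(C)C(C)(C)C)C[C@@]12C
A2 | alternative 1 | tert-butyldimethylsilyl ether of (5R,7R,8S)-guaia-1(10),3-dien-8-ol | CC(C)(C)[Si](C)(C)O[C@H]1CC(C)=C2CC=C(C)[C@H]2C[C@@H]1C(C)C
A3 | alternative 2 | thymol (5-methyl-2-(propan-2-yl)phenol) | Cc1ccc(C(C)C)c(O)c1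
A4 | alternative 2 | 1-diazo-4-[4-methoxy-2-methyl-5-(propan-2-yl)phenyl]butan-2-one | COc1cc(C)c(CCC(=O)C=[N+]=[N-])cc1C(C)C
A5 | alternative 2 | (8aS)-6-methoxy-4-methyl-7-(propan-2-yl)-3,8a-dihydroazulen-1(2H)-one | O=C1CCC2=C(C)C=C(OC)C(C(C)C)=C[C@H]12
A6 | alternative 3 | 6-[(E)-1-(methoxymethoxy)-3-methylbut-1-en-2-yl]-2-methyl-5-(prop-1-en-2-yl)bicyclo[3.1.0]hex-2-ene (C6 substituent exo, cis to the isopropenyl group) | C=C(C)[C@]12CC=C(C)[C@H]1[C@@H]2/C(C(C)C)=C/OCOC
A7 | alternative 3 | methoxymethyl ether of (5R,8S)-guaia-1(10),3,6-trien-8-ol | COCO[C@H]1CC(C)=C2CC=C(C)[C@H]2C=C1C(C)C
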